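Free monomer plus monomer in chains is a conserved sum: the last readings add to 98.8% in dawn and 102% in dusk, with a scatter of 1 percentage point on each reading. So I can follow free monomer and get the other by subtraction.

| flask | free monomer | pre-initiator | remark | time |
|---|---|---|---|---|
| dawn | 0.30 M | 3.8 mM | run made earlier |  |
| dusk | 0.30 M | 11 mM | run made earlier |  |
| cedar | 0.30 M | 5.7 mM |  | 6.0 d |
| maple | 1.2 M | 5.7 mM |  | 6.0 d |

| run | time / h | monomer in chains / % | free monomer / % |
|---|---|---|---|
| dawn | 1.50 | 2.7 | 98.8 |
| dawn | 4.00 | 5.7 | 95.8 |
| dawn | 8.00 | 13.2 | 87.6 |
| dawn | 12.0 | 17.1 | 82.7 |
| dawn | 20.0 | 23.9 | 74.9 |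
| dawn | 25.0 | 27.7 | 72.1 |
| dawn | 30.0 | 27.0 | 71.8 |
| dusk | 2.50 | 7.3 | 91.0 |
| dusk | 4.00 | 12.6 | 88.4 |
| dusk | 5.00 | 15.7 | 82.4 |
| dusk | 8.00 | 22.6 | 75.0 |
| dusk | 12.0 | 30.6 | 71.9 |
| dusk | 20.0 | 35.1 | 65.2 |
| dusk | 30.0 | 39.7 | 62.5 |

(readings scatter by 1 percentage point)

- which of the two ends with the longer chains by the average number of monomer units in a chain (chains begun, living or dead) ("neither" if they lie within 10%) (cedar / maple / neither)
- average number of monomer units in a chain (chains begun, living or dead) at the end, cedar
- average number of monomer units in a chain (chains begun, living or dead) at the end, maple

- the average divides the monomer in chains by the number of chains begun, living and dead together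
- the earlier runs do not show the number of chains; that part of a forecast is a guess

I read the end of each free monomer column. In dawn, from 25.0 h to 30.0 h, free monomer moves 0.3 points, inside the scatter. In dusk, from 20.0 h to 30.0 h, it moves 2.7 points, against 3.1 points in dawn over the same hours. Dusk also ends lower, at 62.5% against 71.8%.

These two last readings stand 9.3 points apart, with a scatter of 1 point. A level set by run-back alone takes no account of pre-initiator, so it does not stop dawn and dusk at different heights, and growth must also die in these runs. Still, for the chain length I reckon with the run-back. I treat adding and losing units at a chain end as a fast step that settles, like a lag reaching its setpoint. In my reckoning, free monomer then heads for a standing level, the equilibrium monomer concentration, whatever the charge. I take dusk, with more pre-initiator than dawn, as the run nearer that level, and I set the level at its last reading, 0.188 M.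

The chain count is a guess: one chain per pre-initiator charged. Length is then charge minus level, divided by pre-initiator. That gives 19.7 for cedar and 178 for maple.

The forecast also says maple, but with 33 and 130. It holds that “both cedar and maple reach this”, the same percentage, where I hold the same level.

The flask gives maple, with 21.3 for cedar and 162 for maple.

    free monomer + initiator → living end + monomer in chains (k = 0.0840 /M/min)
    free monomer + living end → monomer in chains + living end, rate k2*[living end]*[free monomer] (k = 0.320 /M/min)
    monomer in chains + living end → free monomer + living end, rate k3*[living end] as long as [monomer in chains] is above zero (k = 0.0530 /min)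
    2 living end → dead end (k = 0.240 /M/min)
    pre-initiator ⇌ initiator (K = 0.400, k = 0.0140 /min)

Cedar ends at 21.3 against my 19.7, and maple at 162 against my 178. Maple still holds 0.278 M of free monomer, more than my level. The neighbouring flask is maple stopped at 2.5 d. My level gives it the same 178, but its free monomer stands at 0.363 M, and its length is 147.

The earlier runs and the new flask are calculated with made-up constants; the scatter is artificial.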